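E and D are two exits for a molecule of X: at each instant it has some chance of leaving by E and some chance of leaving by D, and the amounts collected show the average ratio of those chances.

| setting | teal | flask |
|---|---|---|
| X | 1.5 M | 1.5 M |
| J | 7.5 mM | 15 mM |
| remark | run made earlier |  |
| time |  | 6.0 min |

teal run (percent of the X charged)

| time / s | X / % | E / % | D / % |
|---|---|---|---|
| 20.0 | 13.7 | 10.8 | 23.5 |
| 40.0 | 4.5 | 14.8 | 29.6 |
| 50.0 | 4.2 | 14.9 | 32.1 |
| 80.0 | 2.2 | 16.5 | 33.1 |
| 90.0 | 1.6 | 15.0 | 34.7 |
| 120 | 0 | 15.1 | 33.5 |

(standard deviation of a reading: 1 percentage point)

- at 6.0 min, what has stopped the reaction, if anything has (no working catalyst is left / it is still moving / forward and back rates have come level / all of X has reacted)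
- conversion of X at 6.0 min
- amount of E at 6.0 min, in percent of the X charged
- amount of D at 6.0 min, in percent of the X charged

- the reaction counts as stopped when no species that holds the X changes by six tenths of a point or more over the second half of the time
- no earlier run changes the charge of J; that part of a forecast is a guess

In the teal run, E over D reads 0.460 at 20.0 s and 0.451 at 120 s, so within the scatter the fork stays the same while X falls, and the two exits appear to depend on X in the same way. My own guess, which no earlier run tests, is that J opens the exit to E and that D needs no J. The last teal reading then gives s = 60.1 /M, and this s, the ratio of E to D per unit of J, is a selectivity factor that you can carry to another charge of J.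

Now turn the question round: for this flask to hold as much E as D, s times J would have to reach 1, but with 15 mM of J it comes to 0.901, so I expect E a little below D.

The forecast gives all of X has reacted, with conversion 99.7 %, E 15.3 % and D 34 %, on these grounds: “E/D stays near 0.45 throughout, so the products appear parallel and stable”. Its E and D stand close to the last teal reading taken over, a ratio of 0.450 against my 0.901.

The flask gives all of X has reacted, with conversion 100 %, E 27.2 % and D 28.1 %.

    X → D (k = 0.0310 /s)
    2 X → G (k = 0.0400 /M/s)
    X + J → J + E (k = 2.00 /M/s)

E over D in this flask is 0.968, beside the 0.901 reckoned from s. Take the neighbouring flask, the same charge of X with 0.037 M of J: the same s gives 2.22, which puts E well above D. That flask holds E 47.0 % and D 19.7 % at 6.00 min, a ratio of 2.39.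

(The runs stem from a simulated flask with constants of no real substance; scatter was added.)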